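The data were computed for substances that don't exist, and the scatter is random.

Reagent is the charge to watch in alder and maple, and I carry one quantity from violet to them: the exposure of target to free catalyst.

| flask | substrate | reagent | free catalyst | remark | time |
|---|---|---|---|---|---|
| violet | 0.10 M | 0.99 equiv | 0.1 mol% | run made earlier |  |
| teal | 0.10 M | 1.3 equiv | 0.1 mol% | run made earlier |  |
| alder | 0.10 M | 0.700 equiv | 0.1 mol% |  | 6.0 min |
| maple | 0.10 M | 0.910 equiv | 0.1 mol% |  | 6.0 min |
- violet (time / min: target / %, substrate / %): 0.333: 15.4, 84.9; 0.500: 20.5, 77.9; 1.00: 35.4, 61.6; 1.50: 46.0, 47.2; 2.50: 58.2, 29.4; 4.00: 64.4, 14.4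
- teal (time / min: target / %, substrate / %): 0.333: 15.2, 83.0; 0.500: 22.6, 75.6; 1.00: 39.5, 57.1; 1.50: 52.3, 41.6; 2.50: 67.5, 22.5; 4.00: 79.6, 8.9

(scatter of a reading: 0.5 percentage points)
* which of the two there is more of at the end, alder (isomer of the product / target)
* which of the two there is more of at the end, maple (isomer of the product / target)
* final target, as a percentage of the substrate charged, in alder
* final target, as a percentage of the substrate charged, in maple
- what is said of target includes crystals
- crystals is a solid; its amount is given per volume of the solution
- the numbers in the tables scatter with a standard deviation of 0.5 percentage points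
- reactions considered so far: reagent + free catalyst -> catalyst intermediate A; substrate + catalyst intermediate A <-> catalyst intermediate B; catalyst intermediate B -> free catalyst + target; target + free catalyst <-> isomer of the product + free catalyst; crystals <-> target

1. The main step alone. Each substrate turned over costs one reagent, so reagent is the limiting reagent in alder (0.700 equiv) and maple (0.910 equiv), and target plus isomer stop at that charge. Violet's substrate falls pseudo-first-order at 0.484 min⁻¹, and its earlier reading at 1.00 min gives about the same constant. At that pace I estimate that the reagent charge is used by 2.49 min in alder and 4.97 min in maple, both earlier than 6.0 min; I call these estimates the reagent-out times.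

2. Add the isomerisation. What is missing from violet's charge is isomer, which climbs from 12.4% at 2.50 min to 21.2% at 4.00 min, so it gains 0.0587 min⁻¹ of the charge. Crystals and the way back already sit inside that reading, so I add nothing for them.

3. Add the catalyst's forms. While reagent lasts I assume about 0.5 of the catalyst is free; after the reagent-out time I take it as wholly free, so those minutes count double. The exposure, the reaction time plus the time after reagent-out 9.51 min, is that value in alder and 7.03 min in maple. Multiplied by violet's gain, it gives isomer 55.8% and target 14.2% in alder, so more isomer than target, and isomer 41.2% and target 49.8% in maple, so more target than isomer.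

The forecast, which parts from me on alder, has target ahead in both flasks, at 39% and 51%, holding that “both are nearly equilibrated”.

Alder ends with target 21.7% and isomer 48.1%, so the answer for alder is isomer of the product.

Maple ends with target 47.9% and isomer 41.4%, so the answer for maple is target.

    reagent + free catalyst → catalyst intermediate A (k = 201 L mol⁻¹ s⁻¹)
    substrate + catalyst intermediate A ⇌ catalyst intermediate B (K = 120 L mol⁻¹, k = 143 L mol⁻¹ s⁻¹)
    catalyst intermediate B → free catalyst + target (k = 543 s⁻¹)
    target + free catalyst ⇌ isomer of the product + free catalyst, rate k4*[free catalyst]*[target] forward; the back reaction follows from the equilibrium constant (K = 5.00, k = 71.3 L mol⁻¹ s⁻¹)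
    crystals ⇌ target, rate k5*(cs5 - [target]) while solid is left; crystals form when [target] > cs5 (solubility = 35.0 mM, k = 0.212 s⁻¹)

Maple's exposure of 7.03 min gave my estimate of 41.2% of isomer, and maple holds 41.4%, while alder's exposure of 9.51 min gave an estimate 7.7 percentage points above what alder holds. The neighbour is maple with 0.06 mol% of free catalyst. Scaling by the catalyst, I estimate its reagent-out time at 8.28 min, later than 6.0 min, so no minute counts double; its exposure is 3.60 min and my estimate of its isomer is 21.1%. That flask holds isomer 21.5%, target 58.0%, and 13% of its reagent.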